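**Plan**

- Retrosynthesis, side chain on C6 numbered C1'–C9': (i) the C3'=O and C8'=O groups go back to the tetrasubstituted C=C of a 2,6,6-trimethylcyclohexene (ozonolysis), and C1'H2–C2'H2 to an alkyne. (ii) The C6–C1' bond is cut to a ring peroxycarbenium ion and an alkynyl donor. (iii) O2–C3 is cut to a hydroperoxy ketal and a secondary mesylate. (iv) C2–C3 is cut to a crotylboration of 4-oxopentanal, with the C1 ester masked as a vinyl group.
- Forward: the C1–C6 chain is built first, the 1,2-dioxane is closed by O-alkylation, the side chain is joined at C6, and the acyclic diketone is released last.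
- Feature used: C6 is the only fully substituted ring carbon and carries O1 and a methyl group, so it is a masked methyl ketone. As its methyl peroxyketal it ionizes to a planar C6=O1+ ion inside the 1,2-dioxane ring, so its configuration need not be set beforehand.
- Stereochemistry: C2 and C3 come from a catalyst-controlled syn-crotylation followed by SN2 inversion at C3. C6 comes from C3 (1,4 across the ring) by axial attack on the ion, which converts both ketal epimers into one configuration.
- Second feature: the C3'(=O)–C(CH3)2–(CH2)3–C8'(=O)CH3 unit is the ozonolysis product of the ring of β-cyclocitral.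

Key step: step 10

Remark: the ketal carbon (later C6) is carried as a mixture of both epimers until step 10 planarizes it; the SMILES of these compounds leave it undefined.
Remark: in step 2 the (S)-acid is assumed to deliver the crotyl group to the Si face of the aldehyde; if the sense proves opposite, the (R)-acid is used.

**Route**

Step 1
Reactants: 1 hex-5-en-2-one
Product: 3 4-oxopentanal, via ozonide 2 (not isolated)
Conditions: O3, CH2Cl2, −78 °C; then Me2S, −78 °C → rt
Reagents that add atoms: ozone, [O-][O+]=O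
Why: Criegee ozonolysis of the terminal alkene with reductive work-up; the methyl ketone is inert and no stereocenter is formed.

Step 2
Reactants: 3 4-oxopentanal; 4 (Z)-crotylboronic acid pinacol ester
Product: 6 (5R,6R)-5-hydroxy-6-methyloct-7-en-2-one, via pinacol borate 5 (not isolated)
Conditions: (S)-TRIP phosphoric acid (5 mol %), 4 Å MS, toluene, −30 °C; then aq. NaHCO3
Reagents that add atoms: none
Why: Chiral phosphoric acid-catalysed crotylboration through a closed chair (Zimmerman–Traxler) transition state, in which the (Z)-boronate gives the syn adduct by Si-face attack on the aldehyde (far more reactive than the ketone); this fixes the later C2 and sets the carbinol carbon opposite to what C3 needs, because step 5 inverts it.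

Step 3
Reactants: 6 (5R,6R)-5-hydroxy-6-methyloct-7-en-2-one
Product: 7 (3R,4R)-3-methyl-7-oxooct-1-en-4-yl methanesulfonate
Conditions: MsCl, Et3N, CH2Cl2, 0 °C
Reagents that add atoms: methanesulfonyl chloride, CS(=O)(=O)Cl
Why: Sulfonylation of the secondary alcohol, with retention at carbon, installs the leaving group for the ring closure.

Step 4
Reactants: 7 (3R,4R)-3-methyl-7-oxooct-1-en-4-yl methanesulfonate
Product: 8 (3R,4R)-7-hydroperoxy-7-methoxy-3-methyloct-1-en-4-yl methanesulfonate (both C7 epimers)
Conditions: urea–H2O2, Sc(OTf)3 (cat.), MeOH, 0 °C → rt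
Reagents that add atoms: hydrogen peroxide (from urea–hydrogen peroxide), OO; methanol, CO
Why: Acid-catalysed perhydrolysis of the methyl ketone in methanol (peroxyketalization) gives the gem-methoxy hydroperoxide; the new centre is immaterial because it is planarized in step 10, and the mesylate and alkene are inert to these conditions.

Step 5
Reactants: 8 (3R,4R)-7-hydroperoxy-7-methoxy-3-methyloct-1-en-4-yl methanesulfonate
Product: 9 (3S)-3-[(2R)-but-3-en-2-yl]-6-methoxy-6-methyl-1,2-dioxane (both C6 epimers)
Conditions: KOtBu (1.05 equiv), 18-crown-6, THF, 0 °C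
Reagents that add atoms: none
Why: Intramolecular O-alkylation of the hydroperoxy ketal (6-exo-tet SN2 by the weakly basic peroxy anion) closes the 1,2-dioxane with inversion at the mesylate carbon, which turns the syn crotyl adduct into the 2,3-anti arrangement with C3 = S.

Step 6
Reactants: 9 (3S)-3-[(2R)-but-3-en-2-yl]-6-methoxy-6-methyl-1,2-dioxane
Product: 12 (2S)-2-[(3S)-6-methoxy-6-methyl-1,2-dioxan-3-yl]propanoic acid, via ozonide 10 (not isolated), via aldehyde 11 (not isolated)
Conditions: O3, CH2Cl2, −78 °C; Me2S; then NaClO2, NaH2PO4, 2-methylbut-2-ene, t-BuOH/H2O, 0 °C → rt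
Reagents that add atoms: ozone, [O-][O+]=O; sodium chlorite, [Na+].[O-]Cl=O
Why: Ozonolysis of the vinyl group followed at once by Pinnick oxidation of the crude aldehyde under buffered, non-basic conditions, so that C2 is not epimerized and the β-peroxy aldehyde is not opened by elimination; the descriptor at C2 changes from R to S only because the carboxyl group outranks C3.

Step 7
Reactants: 12 (2S)-2-[(3S)-6-methoxy-6-methyl-1,2-dioxan-3-yl]propanoic acid
Product: 13 methyl (2S)-2-[(3S)-6-methoxy-6-methyl-1,2-dioxan-3-yl]propanoate (both C6 epimers)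
Conditions: TMSCHN2, toluene/MeOH, 0 °C
Reagents that add atoms: (trimethylsilyl)diazomethane, C[Si](C)(C)C=[N+]=[N-]
Why: Esterification by diazomethane generated in the flask, under neutral conditions that leave C2 and the peroxyketal untouched.

Step 8
Reactants: 14 β-cyclocitral
Product: 15 2-ethynyl-1,3,3-trimethylcyclohex-1-ene
Conditions: dimethyl (1-diazo-2-oxopropyl)phosphonate, K2CO3, MeOH, 0 °C → rt
Reagents that add atoms: dimethyl (1-diazo-2-oxopropyl)phosphonate, COP(=O)(OC)C(=[N+]=[N-])C(C)=O
Why: Seyferth–Gilbert homologation under Ohira–Bestmann conditions; the aldehyde has no α-hydrogen and a fully substituted β-carbon, so neither enolization nor conjugate addition of methoxide interferes.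

Step 9
Reactants: 15 2-ethynyl-1,3,3-trimethylcyclohex-1-ene
Product: 18 potassium trifluoro[(2,6,6-trimethylcyclohex-1-en-1-yl)ethynyl]borate, via lithium acetylide 16 (not isolated), via lithium trimethoxyborate 17 (not isolated)
Conditions: n-BuLi, THF, −78 °C; B(OMe)3, −78 → −20 °C; aq. KHF2, −20 °C → rt
Reagents that add atoms: trimethyl borate, COB(OC)OC; potassium hydrogen difluoride, [K+].F[H-]F
Why: Deprotonation of the terminal alkyne, borylation and fluoride exchange (standard alkynyltrifluoroborate synthesis) should give a bench-stable, non-reducing alkynyl donor.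

Step 10
Reactants: 13 methyl (2S)-2-[(3S)-6-methoxy-6-methyl-1,2-dioxan-3-yl]propanoate; 18 potassium trifluoro[(2,6,6-trimethylcyclohex-1-en-1-yl)ethynyl]borate
Product: 21 methyl (2S)-2-[(3S,6R)-6-methyl-6-[(2,6,6-trimethylcyclohex-1-en-1-yl)ethynyl]-1,2-dioxan-3-yl]propanoate, via alkynyldifluoroborane 19 (not isolated), via peroxycarbenium ion 20 (not isolated)
Conditions: BF3·OEt2 (2.2 equiv), CH2Cl2/MeCN, −40 → 0 °C
Reagents that add atoms: none
Why: Proposed new method: BF3 abstracts fluoride from 18 to give the difluoroborane 19, which binds the ketal methoxy group of either C6 epimer of 13 and ionizes it to the planar C6=O1+ ion 20 (the ether oxygen is more basic than the peroxide oxygens, so the O–O ring stays closed), after which the alkynyl group passes from the methoxyborate to C6; the closest known reactions are the Lewis-acid-mediated additions of allylsilanes, silyl enol ethers and silyl ketene acetals to peroxyketals (Hosomi–Sakurai and Mukaiyama type via peroxycarbenium ions) and the BF3-promoted coupling of alkynyltrifluoroborates with acetals via oxocarbenium ions. No ring is closed; the step forms the C6–C1' bond and the quaternary peroxide centre and joins the two halves of the carbon skeleton. C6 is controlled by C3: in the half-chair of 20 (C5, C6, O1, O2 coplanar) the CH(CH3)CO2Me group at C3 sits pseudo-equatorial and the nucleophile enters on the axial trajectory that leads directly to a chair, that is cis to the C3 substituent, which should give alkynyl axial and methyl equatorial, (3S,6R). The step is stereoconvergent because both ketal epimers give the same ion, and the kinetic product is also the more stable C6 epimer (small sp substituent axial, methyl equatorial), so reversible ionization of the tertiary propargylic C–O bond should not erode it. The selectivities needed are loss of methoxide rather than opening of C6–O1, and attack by the alkynyl carbon rather than by the tetrasubstituted ring alkene of 18; the first rests on the basicity difference of the oxygens, the second on delivery from the boron ate complex.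

Step 11
Reactants: 21 methyl (2S)-2-[(3S,6R)-6-methyl-6-[(2,6,6-trimethylcyclohex-1-en-1-yl)ethynyl]-1,2-dioxan-3-yl]propanoate
Product: 22 methyl (2S)-2-[(3S,6S)-6-methyl-6-[2-(2,6,6-trimethylcyclohex-1-en-1-yl)ethyl]-1,2-dioxan-3-yl]propanoate
Conditions: KO2CN=NCO2K (large excess, in portions), AcOH, CH2Cl2/MeOH, 0 °C → rt
Reagents that add atoms: none
Why: Diimide reduction (concerted syn transfer of H2) should saturate the alkyne via the cis-alkene and leave the tetrasubstituted ring alkene, the O–O bond and the ester alone; no stereocenter is touched, and the C6 descriptor becomes S only because the CIP priorities of C5 and C1' are exchanged.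

Step 12
Reactants: 22 methyl (2S)-2-[(3S,6S)-6-methyl-6-[2-(2,6,6-trimethylcyclohex-1-en-1-yl)ethyl]-1,2-dioxan-3-yl]propanoate
Product: 25 Diacarperoxide B, via inner methoxy hydroperoxide 23 (not isolated), via outer methoxy hydroperoxide 24 (not isolated)
Conditions: O3, CH2Cl2/MeOH (5:1), NaHCO3, −78 °C; then Me2S, −78 °C → rt
Reagents that add atoms: ozone, [O-][O+]=O
Why: Ozonolysis of the electron-rich tetrasubstituted alkene with methanol trapping of the ketone oxide as a methoxy hydroperoxide, which Me2S reduces while the dialkyl peroxide ring is inert; this releases the C3' and C8' ketones without touching C2, C3 or C6.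

**Compound list**

1 | hex-5-en-2-one | CC(=O)CCC=C | starting material
2 | 4-(1,2,4-trioxolan-3-yl)butan-2-one | CC(=O)CCC1OCOO1 | intermediate
3 | 4-oxopentanal | CC(=O)CCC=O | intermediate
4 | 4,4,5,5-tetramethyl-2-[(2Z)-but-2-en-1-yl]-1,3,2-dioxaborolane ((Z)-crotylboronic acid pinacol ester) | C/C=C\CB1OC(C)(C)C(C)(C)O1 | starting material
5 | 4,4,5,5-tetramethyl-2-{[(3R,4R)-3-methyl-7-oxooct-1-en-4-yl]oxy}-1,3,2-dioxaborolane | C=C[C@@H](C)[C@H](OB1OC(C)(C)C(C)(C)O1)CCC(C)=O | intermediate
6 | (5R,6R)-5-hydroxy-6-methyloct-7-en-2-one | C=C[C@@H](C)[C@H](O)CCC(C)=O | intermediate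
7 | (3R,4R)-3-methyl-7-oxooct-1-en-4-yl methanesulfonate | C=C[C@@H](C)[C@H](OS(C)(=O)=O)CCC(C)=O | intermediate
8 | (3R,4R)-7-hydroperoxy-7-methoxy-3-methyloct-1-en-4-yl methanesulfonate | C=C[C@@H](C)[C@H](OS(C)(=O)=O)CCC(C)(OC)OO | intermediate
9 | (3S)-3-[(2R)-but-3-en-2-yl]-6-methoxy-6-methyl-1,2-dioxane | C=C[C@@H](C)[C@@H]1CCC(C)(OC)OO1 | intermediate
10 | (3S)-6-methoxy-6-methyl-3-[(1S)-1-(1,2,4-trioxolan-3-yl)ethyl]-1,2-dioxane | C1(OCOO1)[C@@H](C)[C@@H]2CCC(C)(OC)OO2 | intermediate
11 | (2S)-2-[(3S)-6-methoxy-6-methyl-1,2-dioxan-3-yl]propanal | O=C[C@@H](C)[C@@H]1CCC(C)(OC)OO1 | intermediate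
12 | (2S)-2-[(3S)-6-methoxy-6-methyl-1,2-dioxan-3-yl]propanoic acid | OC(=O)[C@@H](C)[C@@H]1CCC(C)(OC)OO1 | intermediate
13 | methyl (2S)-2-[(3S)-6-methoxy-6-methyl-1,2-dioxan-3-yl]propanoate | COC(=O)[C@@H](C)[C@@H]1CCC(C)(OC)OO1 | intermediate
14 | β-cyclocitral (2,6,6-trimethylcyclohex-1-ene-1-carbaldehyde) | CC1=C(C=O)C(C)(C)CCC1 | starting material
15 | 2-ethynyl-1,3,3-trimethylcyclohex-1-ene | CC1=C(C#C)C(C)(C)CCC1 | intermediate
16 | lithium (2,6,6-trimethylcyclohex-1-en-1-yl)acetylide | [Li+].[C-]#CC1=C(C)CCCC1(C)C | intermediate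
17 | lithium trimethoxy[(2,6,6-trimethylcyclohex-1-en-1-yl)ethynyl]borate | [Li+].CO[B-](OC)(OC)C#CC1=C(C)CCCC1(C)C | intermediate
18 | potassium trifluoro[(2,6,6-trimethylcyclohex-1-en-1-yl)ethynyl]borate | [K+].F[B-](F)(F)C#CC1=C(C)CCCC1(C)C | intermediate
19 | difluoro[(2,6,6-trimethylcyclohex-1-en-1-yl)ethynyl]borane | FB(F)C#CC1=C(C)CCCC1(C)C | intermediate
20 | (3S)-3-[(2S)-1-methoxy-1-oxopropan-2-yl]-6-methyl-1,2-dioxan-6-ylium (C6=O1+ peroxycarbenium ion) | COC(=O)[C@@H](C)[C@@H]1CCC(C)=[O+]O1 | intermediate
21 | methyl (2S)-2-[(3S,6R)-6-methyl-6-[(2,6,6-trimethylcyclohex-1-en-1-yl)ethynyl]-1,2-dioxan-3-yl]propanoate | COC(=O)[C@@H](C)[C@@H]1CC[C@](C)(C#CC2=C(C)CCCC2(C)C)OO1 | intermediate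
22 | methyl (2S)-2-[(3S,6S)-6-methyl-6-[2-(2,6,6-trimethylcyclohex-1-en-1-yl)ethyl]-1,2-dioxan-3-yl]propanoate | COC(=O)[C@@H](C)[C@@H]1CC[C@](C)(CCC2=C(C)CCCC2(C)C)OO1 | intermediate
23 | methyl (2S)-2-[(3S,6R)-6-(3-hydroperoxy-3-methoxy-4,4-dimethyl-8-oxononyl)-6-methyl-1,2-dioxan-3-yl]propanoate | COC(=O)[C@@H](C)[C@@H]1CC[C@](C)(CCC(OC)(OO)C(C)(C)CCCC(C)=O)OO1 | intermediate
24 | methyl (2S)-2-[(3S,6R)-6-(8-hydroperoxy-8-methoxy-4,4-dimethyl-3-oxononyl)-6-methyl-1,2-dioxan-3-yl]propanoate | COC(=O)[C@@H](C)[C@@H]1CC[C@](C)(CCC(=O)C(C)(C)CCCC(C)(OC)OO)OO1 | intermediate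
25 | Diacarperoxide B, methyl (2S)-2-[(3S,6R)-6-(4,4-dimethyl-3,8-dioxononyl)-6-methyl-1,2-dioxan-3-yl]propanoate | COC(=O)[C@@H](C)[C@@H]1CC[C@](C)(CCC(=O)C(C)(C)CCCC(C)=O)OO1 | target

**Count and risks**

Total step count: 12. Longest linear sequence: 10 (steps 1–7, then 10–12); steps 8–9 form the convergent branch.

Steps most likely to fail:

1. Step 10 (Proposed new method). What may go wrong: ionization of the ring C6–O1 bond or Lewis-acid-induced fragmentation of the peroxide instead of loss of methoxide, slow alkynyl transfer to the hindered tertiary cation, or loss of facial selectivity. Fallback with known chemistry, from 13 back to 22: a Hosomi–Sakurai-type reaction of 13 with propargyltrimethylsilane and TiCl4 (CH2Cl2, −78 °C), the established silane addition to peroxyketal-derived cations, should give with the same axial entry the allene methyl (2S)-2-[(3S,6R)-6-methyl-6-(propa-1,2-dien-1-yl)-1,2-dioxan-3-yl]propanoate F1. Ozonolysis (O3, CH2Cl2, −78 °C; Me2S) should cleave it to the aldehyde methyl (2S)-2-[(3S,6R)-6-formyl-6-methyl-1,2-dioxan-3-yl]propanoate F2. In parallel, NaBH4 reduction of 14 gives β-cyclogeraniol F3, which with Ph3P·HBr gives [(2,6,6-trimethylcyclohex-1-en-1-yl)methyl]triphenylphosphonium bromide F4; NaHMDS (THF, −78 °C) converts it into the ylide [(2,6,6-trimethylcyclohex-1-en-1-yl)methylidene]triphenylphosphorane F5. Wittig reaction of F5 with F2 should give the diene methyl (2S)-2-[(3S,6R)-6-methyl-6-[2-(2,6,6-trimethylcyclohex-1-en-1-yl)ethenyl]-1,2-dioxan-3-yl]propanoate F6 (either alkene geometry serves). Diimide reduction of its disubstituted double bond under the conditions of step 11 returns to 22.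

2. Step 5. What may go wrong: E2 elimination of the β-branched secondary mesylate towards the conjugated diene, or a 6-exo displacement so slow that the hydroperoxy ketal decomposes. Fallback, from 3 back to 13, avoiding substitution at a secondary carbon: Wittig reaction of 3 with methyl 2-(triphenylphosphoranylidene)propanoate gives methyl (2E)-2-methyl-6-oxohept-2-enoate F7. Perhydrolysis (urea–H2O2, Sc(OTf)3, MeOH) gives methyl (2E)-6-hydroperoxy-6-methoxy-2-methylhept-2-enoate F8. Amine-mediated intramolecular oxa-Michael addition (Et2NH, CF3CH2OH) closes the ring to methyl 2-(6-methoxy-6-methyl-1,2-dioxan-3-yl)propanoate as the racemic mixture of C2/C3 isomers F9. This route gives up the stereocontrol: the (2S,3S) isomer 13 would have to be isolated by chromatography and preparative HPLC on a chiral phase.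

3. Step 12. What may go wrong: incomplete trapping of the hindered ketone oxide, leading to oligomeric peroxides or a persistent tetrasubstituted ozonide, and over-oxidation during the long exposure the hindered alkene needs. Fallback, from 22 to 25, without ozone: epoxidation with mCPBA (NaHCO3, CH2Cl2, 0 °C) should give the epoxide methyl (2S)-2-[(3S,6R)-6-methyl-6-[2-(2,2,6-trimethyl-7-oxabicyclo[4.1.0]heptan-1-yl)ethyl]-1,2-dioxan-3-yl]propanoate F10. Periodic acid (H5IO6, THF/H2O) opens it to the diol methyl (2S)-2-[(3S,6R)-6-[2-(1,2-dihydroxy-2,6,6-trimethylcyclohexyl)ethyl]-6-methyl-1,2-dioxan-3-yl]propanoate F11 and cleaves the glycol in the same flask to 25.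

Further compounds
F1 | step 10 | methyl (2S)-2-[(3S,6R)-6-methyl-6-(propa-1,2-dien-1-yl)-1,2-dioxan-3-yl]propanoate | COC(=O)[C@@H](C)[C@@H]1CC[C@](C)(C=C=C)OO1
F2 | step 10 | methyl (2S)-2-[(3S,6R)-6-formyl-6-methyl-1,2-dioxan-3-yl]propanoate | COC(=O)[C@@H](C)[C@@H]1CC[C@](C)(C=O)OO1
F3 | step 10 | β-cyclogeraniol, (2,6,6-trimethylcyclohex-1-en-1-yl)methanol | CC1=C(CO)C(C)(C)CCC1
F4 | step 10 | [(2,6,6-trimethylcyclohex-1-en-1-yl)methyl]triphenylphosphonium bromide | CC1=C(C[P+](c2ccccc2)(c2ccccc2)c2ccccc2)C(C)(C)CCC1.[Br-]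
F5 | step 10 | [(2,6,6-trimethylcyclohex-1-en-1-yl)methylidene]triphenylphosphorane | CC1=C(C=P(c2ccccc2)(c2ccccc2)c2ccccc2)C(C)(C)CCC1
F6 | step 10 | methyl (2S)-2-[(3S,6R)-6-methyl-6-[2-(2,6,6-trimethylcyclohex-1-en-1-yl)ethenyl]-1,2-dioxan-3-yl]propanoate | COC(=O)[C@@H](C)[C@@H]1CC[C@](C)(C=CC2=C(C)CCCC2(C)C)OO1
F7 | step 5 | methyl (2E)-2-methyl-6-oxohept-2-enoate | COC(=O)/C(C)=C/CCC(C)=O
F8 | step 5 | methyl (2E)-6-hydroperoxy-6-methoxy-2-methylhept-2-enoate | COC(=O)/C(C)=C/CCC(C)(OC)OO
F9 | step 5 | methyl 2-(6-methoxy-6-methyl-1,2-dioxan-3-yl)propanoate, racemic mixture of C2/C3 isomers | COC(=O)C(C)C1CCC(C)(OC)OO1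
F10 | step 12 | methyl (2S)-2-[(3S,6R)-6-methyl-6-[2-(2,2,6-trimethyl-7-oxabicyclo[4.1.0]heptan-1-yl)ethyl]-1,2-dioxan-3-yl]propanoate | COC(=O)[C@@H](C)[C@@H]1CC[C@](C)(CCC23OC2(C)CCCC3(C)C)OO1
F11 | step 12 | methyl (2S)-2-[(3S,6R)-6-[2-(1,2-dihydroxy-2,6,6-trimethylcyclohexyl)ethyl]-6-methyl-1,2-dioxan-3-yl]propanoate | COC(=O)[C@@H](C)[C@@H]1CC[C@](C)(CCC2(O)C(C)(O)CCCC2(C)C)OO1
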